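**Retrosynthetic overview**
1. The C1 silyl ether is cleaved last. Before that, the ten-membered ring is closed at C8–C9 by an intramolecular carbonyl-ene reaction of a 4-formylbutenolide with its own isopropenyl group, and C8–OH is acetylated.
2. Key C–O bond, C13–OAc: a new γ-acetoxylation of the 3-methyl-4-formylbutenolide (C–N condensation, aza-[3,3] N–O to C–O shift, 1,3-acetate transposition).
3. The butenolide ring is formed first: catalytic asymmetric chromium allylation of a Z-enal (C6–C7, sets C6), lactonisation (C6–O–C12), then acetal hydrolysis to unveil C8=O.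
4. C1–O and the ene donor: Shi epoxidation of the terminal alkene of neryl acetate, then silyl-triflate isomerisation of the epoxide to the allyl silyl ether. The 4Z alkene is bought with neryl acetate.
5. Ring order: butenolide first, carbocycle second.

Assumption: the SMILES is binding, so C4=C5 is Z (C3 and C6 cis) and the stereocentres are 1S, 6R, 8S. Positions C1–C15 follow germacrane numbering; TBS = tert-butyldimethylsilyl.

**Step 1**
Reactants: 1 neryl acetate [(2Z)-3,7-dimethylocta-2,6-dien-1-yl acetate]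
Product: 2 (2Z)-5-[(2S)-3,3-dimethyloxiran-2-yl]-3-methylpent-2-en-1-yl acetate
Conditions: ent-Shi ketone (L-fructose-derived, 30 mol%), Oxone (2KHSO5·KHSO4·K2SO4), K2CO3, Bu4NHSO4, MeCN/dimethoxymethane/aq. Na2B4O7 buffer, 0 °C
Reagents that add atoms: potassium peroxymonosulfate KHSO5, [K+].[O-]S(=O)(=O)OO
Why: Shi asymmetric epoxidation: the chiral dioxirane oxidises only the electron-rich trisubstituted 6,7-alkene (the 2,3-alkene is deactivated by the allylic acetate), and the L-fructose-derived ketone delivers oxygen to the face that makes the future C1–O bond S.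

**Step 2**
Reactants: 2 (6S)-6,7-epoxyneryl acetate
Product: 3 (2Z,6S)-6-[(tert-butyldimethylsilyl)oxy]-3,7-dimethylocta-2,7-dien-1-yl acetate
Conditions: TBSOTf, DBU, toluene, −40 → 23 °C
Reagents that add atoms: tert-butyldimethylsilyl triflate, CC(C)(C)[Si](C)(C)OS(=O)(=O)C(F)(F)F
Why: Silyl-triflate/amidine epoxide-to-allyl-silyl-ether isomerisation: O-silylation, opening at the tertiary carbon and E2 loss of a methyl proton create the isopropenyl group, while the secondary C1–O bond is never broken, so 1S is retained and the alcohol emerges already protected.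

**Step 3**
Reactants: 3 (2Z,6S)-6-(TBS-oxy)-3,7-dimethylocta-2,7-dien-1-yl acetate
Product: 4 (2Z,6S)-6-[(tert-butyldimethylsilyl)oxy]-3,7-dimethylocta-2,7-dien-1-ol
Conditions: K2CO3 (cat.), MeOH, 0 → 23 °C
Reagents that add atoms: none
Why: Base-catalysed transesterification (methanolysis) removes only the primary acetate; the silyl ether, both alkenes and the stereocentre are inert to K2CO3/MeOH.

**Step 4**
Reactants: 4 (2Z,6S)-6-(TBS-oxy)-3,7-dimethylocta-2,7-dien-1-ol
Product: 5 (2Z,6S)-6-[(tert-butyldimethylsilyl)oxy]-3,7-dimethylocta-2,7-dienal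
Conditions: TEMPO (10 mol%), PhI(OAc)2, CH2Cl2, 23 °C
Reagents that add atoms: none
Why: TEMPO/PhI(OAc)2 (oxoammonium) oxidation of the primary allylic alcohol stops at the enal and preserves the Z geometry of neral-type aldehydes; the hindered silyl ether and the 1,1-disubstituted alkene do not react.

**Step 5**
Reactants: 6 methyl acrylate; 7 2,2-dimethoxyacetaldehyde (60% aqueous solution)
Product: 8 methyl 3-hydroxy-4,4-dimethoxy-2-methylidenebutanoate (racemic)
Conditions: DABCO, 1,4-dioxane/H2O, 23 °C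
Reagents that add atoms: none
Why: Morita–Baylis–Hillman reaction: DABCO adds to the acrylate and the resulting enolate attacks the activated α,α-dialkoxy aldehyde; the racemic carbinol centre is removed in the next step.

**Step 6**
Reactants: 8 methyl 3-hydroxy-4,4-dimethoxy-2-methylidenebutanoate
Product: 9 methyl (2Z)-2-(bromomethyl)-4,4-dimethoxybut-2-enoate
Conditions: NBS, Me2S, CH2Cl2, 0 → 23 °C
Reagents that add atoms: N-bromosuccinimide, O=C1CCC(=O)N1Br
Why: Corey–Kim-type activation of the allylic alcohol as an alkoxysulfonium ion followed by SN2′ attack of bromide gives the transposed (Z)-allyl bromide under non-acidic conditions that leave the dimethyl acetal intact.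

**Step 7**
Reactants: 5 (2Z,6S)-6-(TBS-oxy)-3,7-dimethylocta-2,7-dienal; 9 methyl (2Z)-2-(bromomethyl)-4,4-dimethoxybut-2-enoate
Product: 11 (4R,5R)-5-{(1Z,5S)-5-[(tert-butyldimethylsilyl)oxy]-2,6-dimethylhepta-1,6-dien-1-yl}-4-(dimethoxymethyl)-3-methylideneoxolan-2-one, via hydroxy ester 10 (not isolated)
Conditions: CrCl2 (10 mol%), chiral carbazole-bis(oxazoline) ligand (Si-face-selective enantiomer, 12 mol%), Mn powder, Me3SiCl, iPr2NEt, THF, 23 °C; then PPTS, MeOH, 23 °C
Reagents that add atoms: none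
Why: Catalytic asymmetric Nozaki–Hiyama–Kishi-type 2-(alkoxycarbonyl)allylation: the allylchromium from 9 adds through its γ-carbon (C7) to the aldehyde in a closed chair, the ligand directing attack to the Si face to set 6R (C7 forms syn but becomes sp2 in step 8), and acid-catalysed desilylation/lactonisation of 10 forms the lactone C6–O–C12 bond.

**Step 8**
Reactants: 11 (4R,5R)-acetal lactone
Product: 13 (2R)-2-{(1Z,5S)-5-[(tert-butyldimethylsilyl)oxy]-2,6-dimethylhepta-1,6-dien-1-yl}-4-methyl-5-oxo-2,5-dihydrofuran-3-carbaldehyde, via unconjugated aldehyde 12 (not isolated)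
Conditions: PPTS, acetone/H2O (10:1), 55 °C
Reagents that add atoms: water, O
Why: Acetal hydrolysis followed by acid-catalysed enolisation of the β,γ-unsaturated aldehyde 12 and γ-reprotonation moves the exocyclic alkene into the ring (conjugation with both carbonyls), erasing the C7 centre and leaving C6 and C1 untouched.

**Step 9**
Reactants: 13 (2R)-4-methyl-5-oxo-2,5-dihydrofuran-3-carbaldehyde bearing the C6 side chain
Product: 16 [(5R)-5-{(1Z,5S)-5-[(tert-butyldimethylsilyl)oxy]-2,6-dimethylhepta-1,6-dien-1-yl}-4-formyl-2-oxo-2,5-dihydrofuran-3-yl]methyl acetate, via N-acetoxy dienamine 14 (not isolated), via tertiary acetate 15 (not isolated)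
Conditions: MeNH(OAc)·HCl (1.5 equiv), DMSO, 23 → 45 °C
Reagents that add atoms: N-methyl-O-acetylhydroxylamine hydrochloride, CNOC(C)=O.Cl
Why: Proposed new method: formal γ-acetoxylation of a β,β-disubstituted enal, in which condensation of the aldehyde with MeNH–OAc (C–N bond) gives an N-acetoxy iminium whose vinylogous methyl (C13) is deprotonated to dienamine 14, an aza-[3,3] shift breaks the weak N–O bond and forms the C7–O bond (15 after imine hydrolysis), and the resulting tertiary 2-acylallyl acetate transposes by a chloride/acetate SN2′ relay to the primary C13 acetate, driven by reconjugation with aldehyde and lactone; the closest known reactions are the α-acyloxylation of saturated aldehydes and ketones with N-alkyl-O-acylhydroxylamines and the 1,3-acetate shift of Baylis–Hillman acetates, neither shown on enals where γ-selectivity results, and no stereocentre is made while C6 is safe because no base stronger than chloride is present.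

**Step 10**
Reactants: 16 acetoxymethyl formylbutenolide
Product: 18 (1S,6R,8S,4Z)-8,13-diacetoxy-1-[(tert-butyldimethylsilyl)oxy]germacra-4,7(11),10(14)-trien-6,12-olide, via macrocyclic alcohol 17 (not isolated)
Conditions: Me2AlCl (2.5 equiv), CH2Cl2 (0.002 M), −78 → 0 °C; then Ac2O, DMAP, pyridine, 0 °C
Reagents that add atoms: acetic anhydride, CC(=O)OC(C)=O
Why: Lewis-acid-promoted intramolecular carbonyl-ene reaction of the type-two kind: the 1,1-disubstituted alkene attacks the Me2AlCl-activated conjugated aldehyde with transfer of a methyl hydrogen, closing the ten-membered ring at C8–C9 and leaving the 10(14)-methylene, with C8 expected under substrate control (tether on the butenolide face that carries C5, aluminium-bound oxygen turned outward toward the acetoxymethyl group, giving 8S), and the alcohol is then acetylated with retention.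

**Step 11**
Reactants: 18 silyl-protected diacetate
Product: 19 8α,13-diacetoxy-1α-hydroxygermacra-4,7(11),10(14)-trien-6α,12-olide (1S,6R,8S,4Z)
Conditions: HF·pyridine, pyridine, THF, 0 → 23 °C
Reagents that add atoms: none
Why: Fluoride-mediated desilylation (Si–O cleavage) frees the C1 alcohol without touching the two acetates, the butenolide or any stereocentre.

**Compound list**
1 | neryl acetate, (2Z)-3,7-dimethylocta-2,6-dien-1-yl acetate | CC(=O)OC/C=C(/C)CCC=C(C)C | starting material
2 | (2Z)-5-[(2S)-3,3-dimethyloxiran-2-yl]-3-methylpent-2-en-1-yl acetate | CC(=O)OC/C=C(/C)CC[C@@H]1OC1(C)C | intermediate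
3 | (2Z,6S)-6-[(tert-butyldimethylsilyl)oxy]-3,7-dimethylocta-2,7-dien-1-yl acetate | CC(=O)OC/C=C(/C)CC[C@@H](C(C)=C)O[Si](C)(C)C(C)(C)C | intermediate
4 | (2Z,6S)-6-[(tert-butyldimethylsilyl)oxy]-3,7-dimethylocta-2,7-dien-1-ol | OC/C=C(/C)CC[C@@H](C(C)=C)O[Si](C)(C)C(C)(C)C | intermediate
5 | (2Z,6S)-6-[(tert-butyldimethylsilyl)oxy]-3,7-dimethylocta-2,7-dienal | O=C/C=C(/C)CC[C@@H](C(C)=C)O[Si](C)(C)C(C)(C)C | intermediate
6 | methyl acrylate | C=CC(=O)OC | starting material
7 | 2,2-dimethoxyacetaldehyde | COC(OC)C=O | starting material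
8 | methyl 3-hydroxy-4,4-dimethoxy-2-methylidenebutanoate (racemic) | C=C(C(=O)OC)C(O)C(OC)OC | intermediate
9 | methyl (2Z)-2-(bromomethyl)-4,4-dimethoxybut-2-enoate | COC(=O)/C(CBr)=C/C(OC)OC | intermediate
10 | methyl (3R,4R,5Z,9S)-9-[(tert-butyldimethylsilyl)oxy]-3-(dimethoxymethyl)-4-hydroxy-6,10-dimethyl-2-methylideneundeca-5,10-dienoate | C=C(C(=O)OC)[C@@H](C(OC)OC)[C@H](O)/C=C(/C)CC[C@@H](C(C)=C)O[Si](C)(C)C(C)(C)C | intermediate
11 | (4R,5R)-5-{(1Z,5S)-5-[(tert-butyldimethylsilyl)oxy]-2,6-dimethylhepta-1,6-dien-1-yl}-4-(dimethoxymethyl)-3-methylideneoxolan-2-one | C=C1C(=O)O[C@H](/C=C(/C)CC[C@@H](C(C)=C)O[Si](C)(C)C(C)(C)C)[C@@H]1C(OC)OC | intermediate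
12 | (2R,3R)-2-{(1Z,5S)-5-[(tert-butyldimethylsilyl)oxy]-2,6-dimethylhepta-1,6-dien-1-yl}-4-methylidene-5-oxooxolane-3-carbaldehyde | C=C1C(=O)O[C@H](/C=C(/C)CC[C@@H](C(C)=C)O[Si](C)(C)C(C)(C)C)[C@@H]1C=O | intermediate
13 | (2R)-2-{(1Z,5S)-5-[(tert-butyldimethylsilyl)oxy]-2,6-dimethylhepta-1,6-dien-1-yl}-4-methyl-5-oxo-2,5-dihydrofuran-3-carbaldehyde | CC1=C(C=O)[C@@H](/C=C(/C)CC[C@@H](C(C)=C)O[Si](C)(C)C(C)(C)C)OC1=O | intermediate
14 | N-acetoxy-N-methyl-1-[(3E,5R)-5-{(1Z,5S)-5-[(tert-butyldimethylsilyl)oxy]-2,6-dimethylhepta-1,6-dien-1-yl}-3'-methylidene-2-oxooxolan-4-ylidene]methanamine (2-oxo-3-methylidene ring, exocyclic enamine at ring C4) | C=C1C(=O)O[C@H](/C=C(/C)CC[C@@H](C(C)=C)O[Si](C)(C)C(C)(C)C)/C1=C/N(C)OC(C)=O | intermediate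
15 | (2R,3S)-2-{(1Z,5S)-5-[(tert-butyldimethylsilyl)oxy]-2,6-dimethylhepta-1,6-dien-1-yl}-3-formyl-4-methylidene-5-oxooxolan-3-yl acetate | C=C1C(=O)O[C@H](/C=C(/C)CC[C@@H](C(C)=C)O[Si](C)(C)C(C)(C)C)[C@]1(OC(C)=O)C=O | intermediate
16 | [(5R)-5-{(1Z,5S)-5-[(tert-butyldimethylsilyl)oxy]-2,6-dimethylhepta-1,6-dien-1-yl}-4-formyl-2-oxo-2,5-dihydrofuran-3-yl]methyl acetate | CC(=O)OCC1=C(C=O)[C@@H](/C=C(/C)CC[C@@H](C(C)=C)O[Si](C)(C)C(C)(C)C)OC1=O | intermediate
17 | (1S,6R,8S,4Z)-13-acetoxy-1-[(tert-butyldimethylsilyl)oxy]-8-hydroxygermacra-4,7(11),10(14)-trien-6,12-olide | C=C1C[C@H](O)C2=C(COC(C)=O)C(=O)O[C@@H]2/C=C(/C)CC[C@@H]1O[Si](C)(C)C(C)(C)C | intermediate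
18 | (1S,6R,8S,4Z)-8,13-diacetoxy-1-[(tert-butyldimethylsilyl)oxy]germacra-4,7(11),10(14)-trien-6,12-olide | C=C1C[C@H](OC(C)=O)C2=C(COC(C)=O)C(=O)O[C@@H]2/C=C(/C)CC[C@@H]1O[Si](C)(C)C(C)(C)C | intermediate
19 | 8α,13-diacetoxy-1α-hydroxygermacra-4,7(11),10(14)-trien-6α,12-olide | C=C1C[C@H](OC(C)=O)C2=C(COC(C)=O)C(=O)O[C@@H]2/C=C(/C)CC[C@@H]1O | target

**Step count and risk**
Total steps: 11. Longest linear sequence: 9 (steps 1–4 and 7–11); steps 5–6 make the allyl bromide.

The three steps most likely to fail: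

Step 7 (enantio-control at C6 on a Z-enal with a functionalised γ-substituted allyl bromide; which ligand enantiomer gives Si-face attack has to be confirmed on the first run). The fallback sets out from 9 and 5 and comes back at 11, replacing the chromium allyl by a boron allyl under Brønsted-acid control. Borylation of 9 (B2pin2, Pd2(dba)3 cat., KOAc, DMSO, 50 °C) gives methyl (2E)-4,4-dimethoxy-2-[(4,4,5,5-tetramethyl-1,3,2-dioxaborolan-2-yl)methyl]but-2-enoate F1. Allylboration of 5 with it, catalysed by a chiral BINOL-derived phosphoric acid (Si-face-selective enantiomer, toluene, −30 °C), runs through the same closed chair and gives the same syn adduct 10. PPTS/MeOH then closes 10 to 11.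

Step 9 (the new γ-acetoxylation; the tertiary acetate 15 may fail to transpose, or liberated methylamine may add SN2′). The fallback sets out from 13 and comes back at 16 with known enol-ether chemistry. Soft enolisation of 13 (Et3SiOTf, Et3N, CH2Cl2, −78 °C; the silylated aldehyde acidifies only C13–H) gives the silyl dienol ether (5R)-5-{(1Z,5S)-5-[(tert-butyldimethylsilyl)oxy]-2,6-dimethylhepta-1,6-dien-1-yl}-3-methylidene-4-{(E)-[(triethylsilyl)oxy]methylidene}oxolan-2-one F2. NBS (THF, −78 °C) brominates its γ-terminus to (2R)-4-(bromomethyl)-2-{(1Z,5S)-5-[(tert-butyldimethylsilyl)oxy]-2,6-dimethylhepta-1,6-dien-1-yl}-5-oxo-2,5-dihydrofuran-3-carbaldehyde F3. KOAc/18-crown-6 (MeCN, 23 °C) displaces the bromide to give 16.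

Step 10 (ten-membered ring closure; the C8 configuration rests on a conformational argument and is not secured by precedent). The fallback sets out from 16 and comes back at 18, and addresses the C8 configuration only. If the ene reaction gives mainly the 8-epimer, the in-flask acetylation is omitted and the alcohol is purified as (1S,6R,8R,4Z)-13-acetoxy-1-[(tert-butyldimethylsilyl)oxy]-8-hydroxygermacra-4,7(11),10(14)-trien-6,12-olide F4. Mitsunobu esterification (AcOH, PPh3, DIAD, toluene, 0 °C) then forms the C8–O acetate bond with inversion to give 18.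

**Further compounds**
F1 | step 7 | methyl (2E)-4,4-dimethoxy-2-[(4,4,5,5-tetramethyl-1,3,2-dioxaborolan-2-yl)methyl]but-2-enoate | COC(=O)/C(CB1OC(C)(C)C(C)(C)O1)=C/C(OC)OC
F2 | step 9 | (5R)-5-{(1Z,5S)-5-[(tert-butyldimethylsilyl)oxy]-2,6-dimethylhepta-1,6-dien-1-yl}-3-methylidene-4-{(E)-[(triethylsilyl)oxy]methylidene}oxolan-2-one | C=C1C(=O)O[C@H](/C=C(/C)CC[C@@H](C(C)=C)O[Si](C)(C)C(C)(C)C)/C1=C/O[Si](CC)(CC)CC
F3 | step 9 | (2R)-4-(bromomethyl)-2-{(1Z,5S)-5-[(tert-butyldimethylsilyl)oxy]-2,6-dimethylhepta-1,6-dien-1-yl}-5-oxo-2,5-dihydrofuran-3-carbaldehyde | BrCC1=C(C=O)[C@@H](/C=C(/C)CC[C@@H](C(C)=C)O[Si](C)(C)C(C)(C)C)OC1=O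
F4 | step 10 | (1S,6R,8R,4Z)-13-acetoxy-1-[(tert-butyldimethylsilyl)oxy]-8-hydroxygermacra-4,7(11),10(14)-trien-6,12-olide | C=C1C[C@@H](O)C2=C(COC(C)=O)C(=O)O[C@@H]2/C=C(/C)CC[C@@H]1O[Si](C)(C)C(C)(C)C
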